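**Retrosynthetic overview**

1. The plan rests on side-chain C3, a tertiary carbinol carrying CH3, OH and the C2H2–C1H2–OAr arm. This is the pattern left by hydride opening at C2 of a 2,3-epoxy alcohol, so the oxirane (O, C2, C3) is closed by tartrate-controlled epoxidation of the E C2=C3 allylic alcohol 22, which already carries the finished carbocycle.
2. After the key step: C2–O cleavage by an aluminium hydride (C10 is reduced in passing), C1–O aryl ether formation with umbelliferone (Mitsunobu), and C10 re-oxidation.
3. Before it: the C5–C6 bond is made by alkoxide-directed 1,4-addition of a homoallylic Grignard reagent (from but-3-yn-1-ol by methylalumination and formaldehyde capture) to (S)-4-hydroxy-2,4-dimethylcyclohex-2-enone; the enolate is methylated at C11.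
4. The enone comes from geraniol: L-tartrate epoxidation sets C7, reductive transposition gives (S)-linalool, then ozonolysis, isopropenyl addition and ring-closing metathesis build the ring.
5. Ring order: carbocycle C6–C11 (step 11), then the transient oxirane (step 15); the coumarin is bought as umbelliferone.

Key step: step 15

Remarks on the chemistry: locants follow the chain O–C1H2–C2H2–C3(Me)(OH)–C4H2–C5H2 and the ring C6H, C7(Me)(OH), C8H2, C9H2, C10(=O), C11Me2. Carbinol centres that are formed without control and later oxidised (in 14, 15, 16, 24 and 26) are carried as both epimers, and their SMILES leave that centre undefined.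

**Chain fragment**

Step 1
Reactants: 1 but-3-yn-1-ol
Product: 2 tert-butyl(but-3-yn-1-yloxy)dimethylsilane
Conditions: t-BuMe2SiCl, imidazole, CH2Cl2, 0 → 25 °C
Reagents that add atoms: tert-butyldimethylsilyl chloride, CC(C)(C)[Si](C)(C)Cl
Why: Imidazole-promoted silyl ether formation on a primary alcohol should mask the hydroxyl against AlMe3 and n-BuLi in the next step.

Step 2
Reactants: 2 tert-butyl(but-3-yn-1-yloxy)dimethylsilane
Product: 5 (2E)-5-{[tert-butyl(dimethyl)silyl]oxy}-3-methylpent-2-en-1-ol, via alkenylalane 3 (not isolated), via lithium alanate 4 (not isolated)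
Conditions: AlMe3, Cp2ZrCl2 (0.2 equiv), CH2Cl2, 0 → 25 °C; evaporate; n-BuLi, THF–hexane, −78 °C; (CH2O)n, −78 → 25 °C
Reagents that add atoms: trimethylaluminium, C[Al](C)C; paraformaldehyde (as formaldehyde), C=O
Why: Negishi zirconium-catalysed methylalumination adds CH3 and Al syn across the terminal alkyne with Al on the terminal carbon, and the derived alanate is hydroxymethylated by formaldehyde with retention, so the E trisubstituted allylic alcohol should form as one geometric isomer.

Step 3
Reactants: 5 (2E)-5-{[tert-butyl(dimethyl)silyl]oxy}-3-methylpent-2-en-1-ol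
Product: 6 tert-butyl({(3E)-5-[(4-methoxybenzyl)oxy]-3-methylpent-3-en-1-yl}oxy)dimethylsilane
Conditions: NaH, 4-MeOC6H4CH2Cl, Bu4NI (cat.), THF–DMF, 0 → 25 °C
Reagents that add atoms: 4-methoxybenzyl chloride, COc1ccc(CCl)cc1
Why: Williamson etherification of the allylic alkoxide should give a C1 ether that withstands magnesium, fluoride and iodomethane and is later removed oxidatively.

Step 4
Reactants: 6 tert-butyl({(3E)-5-[(4-methoxybenzyl)oxy]-3-methylpent-3-en-1-yl}oxy)dimethylsilane
Product: 7 (3E)-5-[(4-methoxybenzyl)oxy]-3-methylpent-3-en-1-ol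
Conditions: Bu4NF, THF, 0 → 25 °C
Reagents that add atoms: none
Why: Fluoride-induced desilylation should free only the C5 hydroxyl, since the benzyl-type ether is inert to fluoride.

Step 5
Reactants: 7 (3E)-5-[(4-methoxybenzyl)oxy]-3-methylpent-3-en-1-ol
Product: 8 1-({[(2E)-5-bromo-3-methylpent-2-en-1-yl]oxy}methyl)-4-methoxybenzene
Conditions: CBr4, PPh3, CH2Cl2, 0 °C
Reagents that add atoms: carbon tetrabromide, BrC(Br)(Br)Br
Why: The Appel reaction converts a primary alcohol into the bromide under neutral conditions that should spare the allylic ether and the alkene geometry.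

**Ring fragment**

Step 6
Reactants: 9 geraniol
Product: 10 (2S,3S)-2,3-epoxygeraniol, [(2S,3S)-3-methyl-3-(4-methylpent-3-en-1-yl)oxiran-2-yl]methanol
Conditions: Ti(OiPr)4 (0.05 equiv), L-(+)-diethyl tartrate (0.07 equiv), t-BuOOH, 4 Å molecular sieves, CH2Cl2, −20 °C
Reagents that add atoms: tert-butyl hydroperoxide, CC(C)(C)OO
Why: Catalytic Sharpless asymmetric epoxidation of an E trisubstituted allylic alcohol with the L-tartrate should deliver oxygen to the face that gives the (2S,3S) oxirane, which fixes the later C7 carbinol, while the remote 6,7-alkene has no directing hydroxyl and stays intact.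

Step 7
Reactants: 10 (2S,3S)-2,3-epoxygeraniol
Product: 11 (2S,3R)-3-(iodomethyl)-2-methyl-2-(4-methylpent-3-en-1-yl)oxirane
Conditions: PPh3, I2, imidazole, CH2Cl2, 0 °C
Reagents that add atoms: iodine, II
Why: Appel-type iodination of the primary alcohol, buffered by imidazole, should leave the oxirane untouched; no stereocentre reacts and the descriptor at the CH carbon changes only through CIP priority.

Step 8
Reactants: 11 (2S,3R)-3-(iodomethyl)-2-methyl-2-(4-methylpent-3-en-1-yl)oxirane
Product: 12 (S)-linalool, (3S)-3,7-dimethylocta-1,6-dien-3-ol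
Conditions: Zn dust, EtOH, reflux
Reagents that add atoms: none
Why: Zinc insertion into the C–I bond followed by β-elimination of the oxirane oxygen (reductive opening of a 2,3-epoxy iodide) should give the transposed tertiary allylic alcohol, with the tertiary C–O bond and its configuration untouched.

Step 9
Reactants: 12 (S)-linalool
Product: 14 (5S)-5-ethenyl-5-methyloxolan-2-ol (both anomers), via ozonide 13 (not isolated)
Conditions: O3 (1 equiv), CH2Cl2, −78 °C; Me2S, −78 → 25 °C
Reagents that add atoms: ozone, [O-][O+]=O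
Why: Ozonolysis with reductive work-up should cleave the electron-rich trisubstituted alkene much faster than the monosubstituted vinyl group when one equivalent of ozone is used, and the resulting γ-hydroxy aldehyde closes to the lactol.

Step 10
Reactants: 14 (5S)-5-ethenyl-5-methyloxolan-2-ol
Product: 15 (6S)-2,6-dimethylocta-1,7-diene-3,6-diol (both C3 epimers)
Conditions: CH2=C(Me)MgBr (2.5 equiv), THF, 0 → 25 °C
Reagents that add atoms: isopropenylmagnesium bromide, CC(=C)[Mg]Br
Why: Grignard addition to the open hydroxy-aldehyde form of the lactol should give the dienediol; the new secondary carbinol centre is uncontrolled and is erased in step 12.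

Step 11
Reactants: 15 (6S)-2,6-dimethylocta-1,7-diene-3,6-diol
Product: 16 (4S)-2,4-dimethylcyclohex-2-ene-1,4-diol (both C1 epimers)
Conditions: second-generation Grubbs catalyst (0.03 equiv), CH2Cl2 (0.01 M), 40 °C
Reagents that add atoms: none
Why: Ring-closing metathesis between the vinyl and isopropenyl groups should close the six-membered ring as a trisubstituted cyclohexene, driven by loss of ethene, without touching the carbinol stereocentre.

Step 12
Reactants: 16 (4S)-2,4-dimethylcyclohex-2-ene-1,4-diol
Product: 17 (4S)-4-hydroxy-2,4-dimethylcyclohex-2-en-1-one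
Conditions: MnO2 (activated, excess), CH2Cl2, 25 °C
Reagents that add atoms: none
Why: Allylic oxidation with MnO2 should convert both epimers of the secondary allylic alcohol into one enone, and the tertiary alcohol cannot be oxidised.

**Union and endgame**

Step 13
Reactants: 17 (4S)-4-hydroxy-2,4-dimethylcyclohex-2-en-1-one; 8 1-({[(2E)-5-bromo-3-methylpent-2-en-1-yl]oxy}methyl)-4-methoxybenzene
Product: 21 (3R,4S)-4-hydroxy-3-{(3E)-5-[(4-methoxybenzyl)oxy]-3-methylpent-3-en-1-yl}-2,2,4-trimethylcyclohexan-1-one, via Grignard reagent 18 (not isolated), via lithium alkoxide 19 (not isolated), via magnesium enolate 20 (not isolated)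
Conditions: 8, Mg, THF, 25 °C (used at once); 17, LiN(SiMe3)2 (1.0 equiv), THF, −78 °C; combine, −78 → 0 °C; MeI, DMPU, 0 → 25 °C
Reagents that add atoms: iodomethane, CI
Why: The C7 alkoxide binds the Grignard magnesium and delivers the alkyl group to C6 on its own face (hydroxyl-directed 1,4-addition of Grignard reagents to 4-hydroxycyclohex-2-enones), which sets C6 as R with the chain cis to the C7 oxygen, and the regiodefined C10–C11 enolate is then C-methylated at C11 (enolate alkylation), where the methyl group already present makes the product gem-dimethyl without a new stereocentre.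

Step 14
Reactants: 21 (3R,4S)-4-hydroxy-3-{(3E)-5-[(4-methoxybenzyl)oxy]-3-methylpent-3-en-1-yl}-2,2,4-trimethylcyclohexan-1-one
Product: 22 (3R,4S)-4-hydroxy-3-[(3E)-5-hydroxy-3-methylpent-3-en-1-yl]-2,2,4-trimethylcyclohexan-1-one
Conditions: DDQ, CH2Cl2–pH 7 buffer, 0 °C
Reagents that add atoms: none
Why: Oxidative cleavage of the 4-methoxybenzyl ether by DDQ should release the C1 allylic alcohol under near-neutral conditions that the ketone, the tertiary alcohol and the alkene tolerate.

Step 15
Reactants: 22 (3R,4S)-4-hydroxy-3-[(3E)-5-hydroxy-3-methylpent-3-en-1-yl]-2,2,4-trimethylcyclohexan-1-one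
Product: 23 (3R,4S)-4-hydroxy-3-{2-[(2R,3R)-3-(hydroxymethyl)-2-methyloxiran-2-yl]ethyl}-2,2,4-trimethylcyclohexan-1-one
Conditions: Ti(OiPr)4 (0.2 equiv), D-(−)-diethyl tartrate (0.26 equiv), t-BuOOH (2 equiv), 4 Å molecular sieves, CH2Cl2, −20 °C
Reagents that add atoms: tert-butyl hydroperoxide, CC(C)(C)OO
Why: The C1 alkoxide of 22 and tert-butyl peroxide bind the dimeric titanium D-(−)-tartrate complex, and the coordinated peroxide oxygen is transferred to the C2=C3 π bond. Both C–O bonds form in this single concerted oxygen-atom transfer, so the oxirane closes by [2+1] addition without a cationic intermediate and the E geometry is carried into the trans C2/C3 relationship. The closest known reaction is the Sharpless asymmetric epoxidation of geraniol-type E trisubstituted allylic alcohols, for which the D-tartrate gives the (2R,3R) epoxide. C2 and C3 are therefore both set by the tartrate ligand and not by the substrate, because the nearest ring stereocentre (C6) is three bonds from C3 and cannot bias the titanium-bound alkene. The step needs enantioface selectivity at an alkene with no resident bias and chemoselectivity for the only allylic alkene, both secured by the C1 hydroxyl as the titanium anchor; the C10 ketone and the hindered tertiary C7 alcohol are not oxidised. Sub-stoichiometric titanium, molecular sieves and low temperature should keep the C7 hydroxyl from opening the new oxirane at C3.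

Step 16
Reactants: 23 (3R,4S)-4-hydroxy-3-{2-[(2R,3R)-3-(hydroxymethyl)-2-methyloxiran-2-yl]ethyl}-2,2,4-trimethylcyclohexan-1-one
Product: 24 (1S,2R)-2-[(3R)-3,5-dihydroxy-3-methylpentyl]-1,3,3-trimethylcyclohexane-1,4-diol (both epimers at the C10 carbinol)
Conditions: NaAlH2(OCH2CH2OMe)2, THF, 0 → 25 °C
Reagents that add atoms: none
Why: In the reduction of 2,3-epoxy alcohols with this hydride the aluminium bound to the C1 oxygen delivers hydride intramolecularly to C2, which should give the 1,3-diol with the C3–O bond and its R configuration untouched, while the C10 ketone is reduced in the same operation to a carbinol that is re-oxidised in step 18.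

Step 17
Reactants: 24 (1S,2R)-2-[(3R)-3,5-dihydroxy-3-methylpentyl]-1,3,3-trimethylcyclohexane-1,4-diol; 25 umbelliferone
Product: 26 7-{[(3R)-5-[(1R,6S)-3,6-dihydroxy-2,2,6-trimethylcyclohexyl]-3-hydroxy-3-methylpentyl]oxy}-2H-chromen-2-one (both epimers at the C10 carbinol)
Conditions: PPh3, DIAD, THF, 0 → 25 °C
Reagents that add atoms: none
Why: In the Mitsunobu etherification the primary C1 hydroxyl should be activated far faster than the neopentyl secondary C10 hydroxyl or the two tertiary ones, and the acidic 7-hydroxycoumarin displaces the oxyphosphonium group at a carbon that is not stereogenic.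

Step 18
Reactants: 26 7-{[(3R)-5-[(1R,6S)-3,6-dihydroxy-2,2,6-trimethylcyclohexyl]-3-hydroxy-3-methylpentyl]oxy}-2H-chromen-2-one
Product: 27 7-{[(3R)-3-hydroxy-5-[(1R,6S)-6-hydroxy-2,2,6-trimethyl-3-oxocyclohexyl]-3-methylpentyl]oxy}-2H-chromen-2-one (CNP0414652.1)
Conditions: Dess–Martin periodinane, CH2Cl2, 25 °C
Reagents that add atoms: none
Why: Dess–Martin oxidation should convert both epimers of the only secondary alcohol into the C10 ketone, and the tertiary alcohols, the aryl ether and the coumarin lactone are inert to the reagent.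

**Compound list**

1 | but-3-yn-1-ol | C#CCCO | starting material
2 | tert-butyl(but-3-yn-1-yloxy)dimethylsilane | C#CCCO[Si](C)(C)C(C)(C)C | intermediate
3 | [(1E)-4-{[tert-butyl(dimethyl)silyl]oxy}-2-methylbut-1-en-1-yl]dimethylalane (not isolated) | C[Al](C)/C=C(\C)CCO[Si](C)(C)C(C)(C)C | intermediate
4 | lithium butyl[(1E)-4-{[tert-butyl(dimethyl)silyl]oxy}-2-methylbut-1-en-1-yl]dimethylaluminate (not isolated) | [Li+].CCCC[Al-](C)(C)/C=C(\C)CCO[Si](C)(C)C(C)(C)C | intermediate
5 | (2E)-5-{[tert-butyl(dimethyl)silyl]oxy}-3-methylpent-2-en-1-ol | OC/C=C(\C)CCO[Si](C)(C)C(C)(C)C | intermediate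
6 | tert-butyl({(3E)-5-[(4-methoxybenzyl)oxy]-3-methylpent-3-en-1-yl}oxy)dimethylsilane | COc1ccc(COC/C=C(\C)CCO[Si](C)(C)C(C)(C)C)cc1 | intermediate
7 | (3E)-5-[(4-methoxybenzyl)oxy]-3-methylpent-3-en-1-ol | COc1ccc(COC/C=C(\C)CCO)cc1 | intermediate
8 | 1-({[(2E)-5-bromo-3-methylpent-2-en-1-yl]oxy}methyl)-4-methoxybenzene | COc1ccc(COC/C=C(\C)CCBr)cc1 | intermediate
9 | geraniol, (2E)-3,7-dimethylocta-2,6-dien-1-ol | CC(C)=CCC/C(C)=C/CO | starting material
10 | (2S,3S)-2,3-epoxygeraniol | CC(C)=CCC[C@]1(C)O[C@H]1CO | intermediate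
11 | (2S,3R)-3-(iodomethyl)-2-methyl-2-(4-methylpent-3-en-1-yl)oxirane | CC(C)=CCC[C@]1(C)O[C@H]1CI | intermediate
12 | (S)-linalool, (3S)-3,7-dimethylocta-1,6-dien-3-ol | C=C[C@@](C)(O)CCC=C(C)C | intermediate
13 | 3-[(3S)-3-hydroxy-3-methylpent-4-en-1-yl]-5,5-dimethyl-1,2,4-trioxolane (ozonide, not isolated) | C=C[C@@](C)(O)CCC1OOC(C)(C)O1 | intermediate
14 | (5S)-5-ethenyl-5-methyloxolan-2-ol (both anomers) | C=C[C@]1(C)CCC(O)O1 | intermediate
15 | (6S)-2,6-dimethylocta-1,7-diene-3,6-diol (both C3 epimers) | C=C[C@@](C)(O)CCC(O)C(C)=C | intermediate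
16 | (4S)-2,4-dimethylcyclohex-2-ene-1,4-diol (both C1 epimers) | CC1=C[C@@](C)(O)CCC1O | intermediate
17 | (4S)-4-hydroxy-2,4-dimethylcyclohex-2-en-1-one | CC1=C[C@@](C)(O)CCC1=O | intermediate
18 | {(3E)-5-[(4-methoxybenzyl)oxy]-3-methylpent-3-en-1-yl}magnesium bromide (not isolated) | COc1ccc(COC/C=C(\C)CC[Mg]Br)cc1 | intermediate
19 | lithium (1S)-1,3-dimethyl-4-oxocyclohex-2-en-1-olate, the alkoxide of 17 (not isolated) | CC1=C[C@@](C)(O[Li])CCC1=O | intermediate
20 | C10–C11 bromomagnesium enolate of the 1,4-adduct, C7 lithium alkoxide (not isolated) | CC1=C(O[Mg]Br)CC[C@](C)(O[Li])[C@@H]1CC/C(C)=C/COCc1ccc(OC)cc1 | intermediate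
21 | (3R,4S)-4-hydroxy-3-{(3E)-5-[(4-methoxybenzyl)oxy]-3-methylpent-3-en-1-yl}-2,2,4-trimethylcyclohexan-1-one | CC1(C)C(=O)CC[C@](C)(O)[C@@H]1CC/C(C)=C/COCc1ccc(OC)cc1 | intermediate
22 | (3R,4S)-4-hydroxy-3-[(3E)-5-hydroxy-3-methylpent-3-en-1-yl]-2,2,4-trimethylcyclohexan-1-one | CC1(C)C(=O)CC[C@](C)(O)[C@@H]1CC/C(C)=C/CO | intermediate
23 | (3R,4S)-4-hydroxy-3-{2-[(2R,3R)-3-(hydroxymethyl)-2-methyloxiran-2-yl]ethyl}-2,2,4-trimethylcyclohexan-1-one | CC1(C)C(=O)CC[C@](C)(O)[C@@H]1CC[C@@]2(C)O[C@@H]2CO | intermediate
24 | (1S,2R)-2-[(3R)-3,5-dihydroxy-3-methylpentyl]-1,3,3-trimethylcyclohexane-1,4-diol (both C4 epimers, C4 being C10) | CC1(C)C(O)CC[C@](C)(O)[C@@H]1CC[C@@](C)(O)CCO | intermediate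
25 | umbelliferone, 7-hydroxy-2H-chromen-2-one | O=c1ccc2ccc(O)cc2o1 | starting material
26 | 7-{[(3R)-5-[(1R,6S)-3,6-dihydroxy-2,2,6-trimethylcyclohexyl]-3-hydroxy-3-methylpentyl]oxy}-2H-chromen-2-one (both epimers at the C10 carbinol) | CC1(C)C(O)CC[C@](C)(O)[C@@H]1CC[C@@](C)(O)CCOc1ccc2ccc(=O)oc2c1 | intermediate
27 | 7-{[(3R)-3-hydroxy-5-[(1R,6S)-6-hydroxy-2,2,6-trimethyl-3-oxocyclohexyl]-3-methylpentyl]oxy}-2H-chromen-2-one | CC1(C)C(=O)CC[C@](C)(O)[C@@H]1CC[C@@](C)(O)CCOc1ccc2ccc(=O)oc2c1 | target

**Step count**

Total: 18 steps. Longest linear sequence: 13 steps (geraniol 9 to target 27, steps 6–18). The chain branch (steps 1–5) joins at step 13.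

**Steps most likely to fail**

Step 13. Three processes may intervene:
- direct carbonyl addition may compete with alkoxide delivery;
- C-methylation of the hindered magnesium enolate may be slow enough for proton exchange to move the enolate to C9, or for the C7 alkoxide to be O-methylated;
- the homoallylic Grignard reagent may decay through cyclopropylcarbinyl rearrangement if kept warm.

The fallback separates addition from alkylation. It sets out from 17 and 8 and runs the directed addition as before. The enolate 20 is then trapped with Me3SiCl and Et3N to give the C7-silylated trimethylsilyl enol ether F1, which is isolated. MeLi in THF at 0 °C cleaves only the enol silyl ether and regenerates the lithium enolate regiospecifically. Alkylation with MeI and DMPU gives the C7 trimethylsilyl ether of the gem-dimethyl ketone F2. K2CO3 in MeOH removes the silyl group, and the route is rejoined at 21.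

Step 15. The C7 hydroxyl may open the new oxirane at C3 under titanium Lewis acid activation (six-membered ether formation), or the polar substrate may sequester the catalyst and stall turnover. The fallback masks C7 before the epoxidation. It sets out from 21:
- Et3SiOTf and 2,6-lutidine at −78 °C give the C7 triethylsilyl ether F3.
- DDQ releases the silyl-protected allylic alcohol F4.
- The same titanium D-tartrate epoxidation gives the silyl-protected (2R,3R)-epoxy alcohol F5.
- NaAlH2(OCH2CH2OMe)2 opens it at C2 and reduces C10 to give the C7 triethylsilyl ether of the tetraol F6.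
- Bu4NF removes the silyl group, and the route is rejoined at 24.

Step 17. Activation may spread to the C10 hydroxyl, or the activated C1 position may be captured intramolecularly by the C3 hydroxyl instead of the phenol. The fallback replaces the redox condensation by a two-stage displacement. It sets out from 24: TsCl in pyridine at 0 °C sulfonylates only the primary hydroxyl to give the C1 mono-tosylate F7. Umbelliferone 25 with K2CO3 in DMF at 50 °C then displaces the tosylate, and the route is rejoined at 26.

**Further compounds**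

F1 | step 13 | C7-O-trimethylsilyl, C10-O-trimethylsilyl enol ether of the 1,4-adduct | CC1=C(O[Si](C)(C)C)CC[C@](C)(O[Si](C)(C)C)[C@@H]1CC/C(C)=C/COCc1ccc(OC)cc1
F2 | step 13 | C7 trimethylsilyl ether of 21 | CC1(C)C(=O)CC[C@](C)(O[Si](C)(C)C)[C@@H]1CC/C(C)=C/COCc1ccc(OC)cc1
F3 | step 15 | C7 triethylsilyl ether of 21 | CC1(C)C(=O)CC[C@](C)(O[Si](CC)(CC)CC)[C@@H]1CC/C(C)=C/COCc1ccc(OC)cc1
F4 | step 15 | C7 triethylsilyl ether of 22 | CC1(C)C(=O)CC[C@](C)(O[Si](CC)(CC)CC)[C@@H]1CC/C(C)=C/CO
F5 | step 15 | C7 triethylsilyl ether of 23 | CC1(C)C(=O)CC[C@](C)(O[Si](CC)(CC)CC)[C@@H]1CC[C@@]2(C)O[C@@H]2CO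
F6 | step 15 | C7 triethylsilyl ether of 24 | CC1(C)C(O)CC[C@](C)(O[Si](CC)(CC)CC)[C@@H]1CC[C@@](C)(O)CCO
F7 | step 17 | C1 4-methylbenzenesulfonate of 24 | CC1(C)C(O)CC[C@](C)(O)[C@@H]1CC[C@@](C)(O)CCOS(=O)(=O)c1ccc(C)cc1
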